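(All constants were drawn at random within sensible limits; the flask was simulated.)

We follow one ratio through this flask: how fast the solid can feed the solution, set against how fast partner decays on its own.

solid substrate 49 mM; partner 0.900 equiv; time 3.0 h

1. amount of target and solid product together at 3.0 h, in percent of the solid substrate charged
2. concentration of dissolved substrate in solution at 3.0 h, in percent of saturation

- in percentages every species weighs as the solid substrate in it: one side product counts as two
- for target the solid product is counted in
- for a step with 2 of a species take k times the square, and two of it per event
- as a solid, counted per litre of solution: solid substrate, solid product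
- at the start none of the solid substrate is in solution
- dissolved substrate means what is dissolved; the solid is not counted in it
- run time (flask): 3.0 h

    solid substrate ⇌ dissolved substrate, rate k1*(cs1 - [dissolved substrate]) while solid is left; crystals form when [dissolved substrate] > cs1 (cs1 = 33 mM, k1 = 1.8 × 10⁻⁴ s⁻¹)
    dissolved substrate + partner → target (k2 = 0.20 M⁻¹ s⁻¹)
    2 dissolved substrate → side product (k3 = 0.41 M⁻¹ s⁻¹)
    solid product ⇌ target, rate k4*(cs4 - [target]) while solid is left; crystals form when [target] > cs4 (cs4 = 1.7 mM, k4 = 0.0041 s⁻¹)
    partner → decomposed reagent (k5 = 8.7 × 10⁻⁴ s⁻¹)
    target ⇌ isomer of the product (K6 = 0.56, k6 = 6.0 × 10⁻⁴ s⁻¹)

Counted in fractions of the charge, dissolution into an empty solution delivers at most 0.436 h⁻¹, while the charged partner first decays at 2.82 h⁻¹. Their quotient is the feed ratio, 0.155, and it stands well below one.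

For a bound from above, we let every dissolved substrate meet partner from the first moment. Partner then lasts 0.642 h, and target in all forms reaches 28.0%.

For an estimate from below, we hold dissolved substrate at the level it keeps against the full partner, which consumes it in a pseudo-first-order way. The share of partner going to target rather than to decay is then feed/(feed+one), so target in all forms reaches 12.1%. This is a hand estimate, not a strict limit: it neglects the side product and the rise from zero.

The isomer of the product relaxes quickly. Against dissolved target held at its solubility it takes 1.94%, which y does not count. So we expect y between 10.1% and 26.1%, the lower end being an estimate.

The forecast gives 17.4% and 1.5%, holding that “the slow dissolution keeps dissolved substrate at only a few mM”, and its y lies inside our bracket .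

The simulation gives 15.3% and 1.52%, and this y also lies inside . In this flask at 1.21 h, partner goes to decomposed reagent 1.7 times as fast as to target. By the asked time, 80.8% of the partner charged stands as decomposed reagent. In the neighbour flask with 1.50 equiv of partner, the feed ratio falls to 0.0929, which puts our expected y between 10.8% and 32.4%, and there it stands at 21.3%.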